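## Analysis of the target

Germacrane numbering is used for all intermediates: ring carbons C1–C10, lactone carbons C11–C13, C14 = methyl on C10, C15 = CH2OH on C4; α/β refer to the usual flat drawing.

- The target is a germacranolide. A ten-membered carbocycle (C1–C10) carries a trans-fused α-methylene-γ-butyrolactone across C6–C7 (O on C6, C11=C13 exocyclic) and, on the C8 oxygen, the ester of (2Z)-2-(hydroxymethyl)but-2-enoic acid.
- Six contiguous ring carbons, C10–C1–C2–C3–C4–C5, form one unit: a C1–C10 epoxide, a Z C2=C3 bond, and a C4=C5 bond whose ring neighbours C3 and C6 are cis (4E by CIP because of C15–O).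
- This unit is a cyclodeca-1(10),2,4-triene in which only the terminal trisubstituted double bond is epoxidised. Such a triene is the ring-opened valence isomer of a bicyclo[4.4.0]deca-2,4-diene, that is, a eudesma-1,3-diene with a C5–C10 bond. The strategy rests on this feature.
- There are five stereocentres, all R. C1 and C10 form a trans epoxide (from an E C1=C10 olefin; O is β at C1, C14 is β). C6 carries O α, C7 carries C11 β, C8 carries O β (H6/H7 trans, H7/H8 cis).
- The epoxide carbons are separated from the C6–C8 cluster by sp2 carbons on one side and a CH2 on the other, so an open-chain precursor offers no relay between them.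
- Sensitive groups: the vinyl epoxide (acid, Pd(0), low-valent metals), the α-methylene lactone (Michael acceptor, base, hydride), and the Z-acyl group, which isomerises to E under nucleophilic acyl-transfer catalysis. A free 8β-OH could translactonise.
- The difficulty is a strained medium ring in which seven of ten ring atoms are sp2 or epoxide carbons. Seco precursors are (Z,Z)-dienyl aldehydes or metals that isomerise or electrocyclise, and two olefin geometries and the epoxide configuration have to be fixed together with the ring.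

## Retrosynthetic reasoning

**32 ⇒ 31.** Only the two primary allylic silyl ethers are removed at the end, with buffered fluoride. All sensitive functions are already in place and no redox step follows the key step.

**31 ⇒ 30 ⇒ 29 (key disconnection).** The two epoxide C–O bonds are removed to give the E C1=C10 olefin of triene 30, and the C5–C10 bond is then re-formed to give the cis-fused decalin diene 29. Any other cut of the ten-membered ring leaves a (Z,Z)-dienyl chain end. This cut instead gives a rigid bicycle in which all stereocentres can be set by chair conformations. The forward reaction must open 29 photochemically with one sense of conrotation (4,5-cis and 1(10)-trans) and then transfer oxygen to C1=C10 only. The geometry demands a cis ring fusion with H-5 and C14 both α, held in one chair by the trans-lactone.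

**29 ⇒ 22 + 28.** The C8–O ester bond is formed with inversion. The alcohol can then be the equatorial 8α epimer 22, which is the epimer the ring-B closure tolerates best, and the isomerisation-prone Z-acid 28 never meets an acyl-transfer catalyst.

**22 ⇒ 21 ⇒ 19.** The lactone C–O bond and the C6–C7 bond are cut together. An intramolecular allylation of the C6 aldehyde by a 2-(alkoxycarbonyl)allyl metal closes ring B, sets C6 and C7 in a chair, and delivers the α-methylene lactone directly.

**19 ⇒ 18 ⇒ 16 + 17.** The C7=C11 bond comes from cross-metathesis of a terminal vinyl group with acrylate 17. The aldehyde is kept as its dimethyl acetal until just before use.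

**16 ⇒ 15 ⇒ 14 ⇒ 12.** The ring-A diene and the C15 oxygen arise by 1,2-reduction and acid transposition of the doubly vinylogous silyl ester 12. This moves the oxygen function from C1 to C15 and leaves C1=C2–C3=C4.

**12 ⇒ 10 ⇒ 5 + 8.** The quaternary C10 is built by two α′-alkylations next to the C5 stereocentre. Methyl enters last, anti to the C5 substituent, so C9 ends cis to C6 (the future cis fusion). C8 comes from the chiral pool through triflate 8, made from diol 6.

**5 ⇒ 4 ⇒ 3 ⇒ 1 + 2.** The cyclohexenone is made by a catalytic enantioselective Diels–Alder reaction and Saegusa oxidation. Only C5 survives from this step and it relays to all later centres. The C4 centre is planarised in 5.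

**28 ⇒ 26 ⇒ 25 ⇒ 24 ⇒ 23.** The Z-acid comes from crotonaldehyde through α-iodination, reduction, silylation and stereoretentive lithiation–carboxylation.

## Alternatives that were turned down

**Alternative 1:** (textbook) Cut C6–C7 and the lactone C–O bond of 31. The forward step is an intramolecular chromium- or zinc-mediated Barbier allylation–lactonisation of seco-aldehyde A1. Reasons against:
- A1 is a 2,4-dienal with a cis C4=C5 bond. This 1-oxatriene is set up for 6π-oxa-electrocyclisation to a 2H-pyran and for Z→E isomerisation through its dienol.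
- The vinyl epoxide would have to survive low-valent chromium and Lewis-acidic Cr(III).
- The two Z olefins, the epoxide and C8 must each be set by a separate reagent-controlled event along a long linear chain.
- The ring closure itself has to pay the strain of a ring with seven sp2-type atoms.

**Alternative 2:** Cut C2=C3 of 31. The forward step is ring-closing metathesis of tetraene A2. Reasons against:
- Nothing enforces Z geometry at C2=C3 in a strained ten-membered ring.
- The ruthenium carbene formed at the dienyl terminus can back-bite onto C4=C5 and truncate the chain.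
- A2 already needs all five stereocentres and the cis C4=C5 olefin, so the step count is no lower and the key step builds only one bond.

**Alternative 3:** Cut C8–C9 and regenerate a C1–C6 bond. The forward step is an anionic oxy-Cope ring expansion of dialkenyl cyclohexadienol A3 to the C6-keto cyclodecatriene. It would deliver the whole triene at once. Reasons against:
- A3 can only come from 1,2-addition to dienone A4, which is the non-aromatic keto tautomer of a phenol and cannot be handled.
- A3 itself would aromatise by loss of water.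
- C7 and C8 would be set only by enolate protonation and enol ether geometry.

Key step: step 19

Remark on the chemistry: the oxazaborolidine antipode in step 1 is the one that the accepted facial model for α-unsubstituted enals assigns to the (6R) adduct; if the sense is opposite, the commercial enantiomer is used and nothing else changes.

## Route

Step 1
Reactants: 1 2-(trimethylsilyloxy)buta-1,3-diene; 2 (2E)-4,4-dimethoxybut-2-enal
Product: 3 (1R,6R)-6-(dimethoxymethyl)-4-(trimethylsilyloxy)cyclohex-3-ene-1-carbaldehyde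
Conditions: (S)-B-(o-tolyl)oxazaborolidine from diphenylprolinol·Tf2NH (10 mol %), CH2Cl2, −78 °C
Reagents that add atoms: none
Why: Catalytic enantioselective Diels–Alder reaction with a cationic oxazaborolidine Lewis acid; the nucleophilic CH2 terminus next to C–OSi bonds to the enal β-carbon ("para" adduct), and the catalyst shields one face of the bound s-trans enal, which sets C5 (the C4 centre is erased in step 3).

Step 2
Reactants: 3 (1R,6R)-6-(dimethoxymethyl)-4-(trimethylsilyloxy)cyclohex-3-ene-1-carbaldehyde
Product: 4 (1R,6R)-6-(dimethoxymethyl)-4-oxocyclohex-2-ene-1-carbaldehyde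
Conditions: Pd(OAc)2 (1.1 equiv), MeCN, 23 °C
Reagents that add atoms: none
Why: Saegusa–Ito oxidation; the regiodefined silyl enol ether gives the C2=C3 enone only, which blocks C2 against enolisation and later becomes part of the diene.

Step 3
Reactants: 4 (1R,6R)-6-(dimethoxymethyl)-4-oxocyclohex-2-ene-1-carbaldehyde
Product: 5 (5R)-4-[(tert-butyldimethylsilyloxy)methylidene]-5-(dimethoxymethyl)cyclohex-2-en-1-one (E/Z mixture at the enol ether)
Conditions: TBSCl, Et3N, DMAP (cat.), CH2Cl2, 0 °C
Reagents that add atoms: tert-butyldimethylsilyl chloride CC(C)(C)[Si](C)(C)Cl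
Why: O-silylation of the vinylogous acid (γ-formyl enone) at the aldehyde-derived oxygen, as with 2-formyl ketones; C4 becomes planar and C15 is masked, giving a doubly vinylogous silyl ester.

Step 4
Reactants: 6 (2R)-but-3-ene-1,2-diol
Product: 8 (2R)-2-(tert-butyldimethylsilyloxy)but-3-en-1-yl trifluoromethanesulfonate, via hydroxy triflate 7 (not isolated)
Conditions: Tf2O (1.0 equiv), 2,6-lutidine, CH2Cl2, −78 °C; then TBSOTf, −78 → −30 °C; used at once
Reagents that add atoms: triflic anhydride O=S(=O)(OS(=O)(=O)C(F)(F)F)C(F)(F)F; tert-butyldimethylsilyl triflate CC(C)(C)[Si](C)(C)OS(=O)(=O)C(F)(F)F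
Why: One-pot selective sulfonylation of the primary hydroxyl followed by silylation of the secondary one; the stereocentre (future C8) is untouched.

Step 5
Reactants: 5 (5R)-4-[(tert-butyldimethylsilyloxy)methylidene]-5-(dimethoxymethyl)cyclohex-2-en-1-one; 8 (2R)-2-(tert-butyldimethylsilyloxy)but-3-en-1-yl trifluoromethanesulfonate
Product: 10 (5R,6R)-6-[(2S)-2-(tert-butyldimethylsilyloxy)but-3-en-1-yl]-4-[(tert-butyldimethylsilyloxy)methylidene]-5-(dimethoxymethyl)cyclohex-2-en-1-one, via lithium dienolate 9 (not isolated)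
Conditions: LDA, THF, −78 °C; then 8, DMPU, −78 → −40 °C
Reagents that add atoms: none
Why: Stork–Danheiser-type kinetic α′-deprotonation (C10 is the only acidic position) and SN2 alkylation by the primary triflate; the C10 configuration formed here is irrelevant because step 6 passes through the enolate again.

Step 6
Reactants: 10 (5R,6R)-6-[(2S)-2-(tert-butyldimethylsilyloxy)but-3-en-1-yl]-4-[(tert-butyldimethylsilyloxy)methylidene]-5-(dimethoxymethyl)cyclohex-2-en-1-one
Product: 12 (5S,6S)-6-[(2S)-2-(tert-butyldimethylsilyloxy)but-3-en-1-yl]-4-[(tert-butyldimethylsilyloxy)methylidene]-5-(dimethoxymethyl)-6-methylcyclohex-2-en-1-one, via lithium dienolate 11 (not isolated)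
Conditions: LDA, THF, −78 → −40 °C; then MeI, DMPU, −78 → −20 °C
Reagents that add atoms: iodomethane CI
Why: Second α′-alkylation; methyl iodide should approach the tetrasubstituted enolate anti to the adjacent C5 dimethoxymethyl group (C4 is planar and exerts no bias), so C14 ends trans to C6 and C9 cis to C6, the relationship that becomes the cis ring fusion.

Step 7
Reactants: 12 (5S,6S)-6-[(2S)-2-(tert-butyldimethylsilyloxy)but-3-en-1-yl]-4-[(tert-butyldimethylsilyloxy)methylidene]-5-(dimethoxymethyl)-6-methylcyclohex-2-en-1-one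
Product: 14 (5R,6R)-5-[(2S)-2-(tert-butyldimethylsilyloxy)but-3-en-1-yl]-6-(dimethoxymethyl)-5-methylcyclohexa-1,3-diene-1-carbaldehyde, via dienyl alcohol 13 (not isolated)
Conditions: DIBAL-H, CH2Cl2, −78 °C; Rochelle-salt work-up; then oxalic acid (cat.), wet SiO2, CH2Cl2, 0 °C
Reagents that add atoms: none
Why: Stork–Danheiser reduction–transposition in its doubly vinylogous form; 1,2-reduction gives a dienylic alcohol whose ionisation is assisted by the silyloxy terminus, and collapse to the aldehyde places the double bonds at C1=C2 and C3=C4 under conditions too mild for the dimethyl acetal.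

Step 8
Reactants: 14 (5R,6R)-5-[(2S)-2-(tert-butyldimethylsilyloxy)but-3-en-1-yl]-6-(dimethoxymethyl)-5-methylcyclohexa-1,3-diene-1-carbaldehyde
Product: 15 [(5R,6R)-5-[(2S)-2-(tert-butyldimethylsilyloxy)but-3-en-1-yl]-6-(dimethoxymethyl)-5-methylcyclohexa-1,3-dien-1-yl]methanol
Conditions: NaBH4, CeCl3·7H2O, MeOH, −40 °C
Reagents that add atoms: none
Why: Luche 1,2-reduction of the dienal to the C15 carbinol; the diene is not touched.

Step 9
Reactants: 15 [(5R,6R)-5-[(2S)-2-(tert-butyldimethylsilyloxy)but-3-en-1-yl]-6-(dimethoxymethyl)-5-methylcyclohexa-1,3-dien-1-yl]methanol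
Product: 16 tert-butyldiphenylsilyl ether of 15
Conditions: TBDPSCl, imidazole, CH2Cl2, 0 → 23 °C
Reagents that add atoms: tert-butyldiphenylsilyl chloride CC(C)(C)[Si](Cl)(c1ccccc1)c1ccccc1
Why: Silylation of the primary alcohol with a group that outlasts the later removal of the secondary TBS ether at C8.

Step 10
Reactants: 16 tert-butyldiphenylsilyl ether of 15; 17 methyl 2-(bromomethyl)prop-2-enoate
Product: 18 methyl (2Z,4S)-2-(bromomethyl)-4-(tert-butyldimethylsilyloxy)-5-[(1R,6R)-5-(tert-butyldiphenylsilyloxymethyl)-6-(dimethoxymethyl)-1-methylcyclohexa-2,4-dien-1-yl]pent-2-enoate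
Conditions: second-generation Ru NHC isopropoxybenzylidene catalyst (10 mol %), 17 (5 equiv), CH2Cl2, 40 °C
Reagents that add atoms: none
Why: Olefin cross-metathesis of the only terminal alkene with the 1,1-disubstituted acrylate; the thermodynamic isomer with the ester trans to the chain is expected, and the cyclic diene is a poor metathesis substrate.

Step 11
Reactants: 18 methyl (2Z,4S)-2-(bromomethyl)-4-(tert-butyldimethylsilyloxy)-5-[(1R,6R)-5-(tert-butyldiphenylsilyloxymethyl)-6-(dimethoxymethyl)-1-methylcyclohexa-2,4-dien-1-yl]pent-2-enoate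
Product: 19 methyl (2Z,4S)-2-(bromomethyl)-4-(tert-butyldimethylsilyloxy)-5-[(1R,6R)-5-(tert-butyldiphenylsilyloxymethyl)-6-formyl-1-methylcyclohexa-2,4-dien-1-yl]pent-2-enoate
Conditions: TESOTf, 2,4,6-collidine, CH2Cl2, 0 °C; then H2O
Reagents that add atoms: water O
Why: Chemoselective cleavage of the dimethyl acetal through a collidinium intermediate under non-acidic conditions, so the β,γ-unsaturated α-branched aldehyde is released without enolisation at C5 and the silyl ethers stay.

Step 12
Reactants: 19 methyl (2Z,4S)-2-(bromomethyl)-4-(tert-butyldimethylsilyloxy)-5-[(1R,6R)-5-(tert-butyldiphenylsilyloxymethyl)-6-formyl-1-methylcyclohexa-2,4-dien-1-yl]pent-2-enoate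
Product: 21 8α-(tert-butyldimethylsilyloxy)-15-(tert-butyldiphenylsilyloxy)-5αH-10-epi-eudesma-1,3,11(13)-trien-6α,12-olide (cis-fused, C14 α), via hydroxy ester 20 (not isolated)
Conditions: CrCl2 (5 equiv), THF, 0.005 M, 23 °C; aq. NH4Cl; PPTS (cat.) to complete lactonisation if needed
Reagents that add atoms: none
Why: Intramolecular Nozaki–Hiyama-type Barbier allylation followed by lactonisation; the Zimmerman–Traxler chair is fused trans to the forming ring-B chair, in which C6–O, C7–C11 and the C8 silyloxy group are equatorial and only C1 is axial, so C6 (O α) and C7 (C11 β) are set relative to C5, C8 and C10 and the lactone is trans.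

Step 13
Reactants: 21 8α-(tert-butyldimethylsilyloxy)-15-(tert-butyldiphenylsilyloxy)-5αH-10-epi-eudesma-1,3,11(13)-trien-6α,12-olide
Product: 22 8α-hydroxy-15-(tert-butyldiphenylsilyloxy)-5αH-10-epi-eudesma-1,3,11(13)-trien-6α,12-olide
Conditions: HF·pyridine, pyridine, THF, 0 → 23 °C
Reagents that add atoms: none
Why: Acidic fluoride removes the secondary TBS ether much faster than the primary TBDPS ether; lactone and diene tolerate the buffered medium.

Step 14
Reactants: 23 (2E)-but-2-enal
Product: 24 (2Z)-2-iodobut-2-enal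
Conditions: I2, K2CO3, DMAP (cat.), THF/H2O, 23 °C
Reagents that add atoms: iodine II
Why: α-Iodination of the enal by conjugate addition of the amine, iodination of the enolate and elimination; the formyl group stays trans to the methyl group, so iodine is cis to it.

Step 15
Reactants: 24 (2Z)-2-iodobut-2-enal
Product: 25 (2Z)-2-iodobut-2-en-1-ol
Conditions: NaBH4, MeOH, 0 °C
Reagents that add atoms: none
Why: 1,2-Reduction of the aldehyde; the olefin geometry is not affected.

Step 16
Reactants: 25 (2Z)-2-iodobut-2-en-1-ol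
Product: 26 tert-butyl{[(2Z)-2-iodobut-2-en-1-yl]oxy}dimethylsilane
Conditions: TBSCl, imidazole, CH2Cl2, 23 °C
Reagents that add atoms: tert-butyldimethylsilyl chloride CC(C)(C)[Si](C)(C)Cl
Why: Standard silylation of the primary allylic alcohol.

Step 17
Reactants: 26 tert-butyl{[(2Z)-2-iodobut-2-en-1-yl]oxy}dimethylsilane
Product: 28 (2Z)-2-[(tert-butyldimethylsilyloxy)methyl]but-2-enoic acid, via vinyllithium 27 (not isolated)
Conditions: t-BuLi (2.1 equiv), Et2O, −78 °C; CO2; 1 M HCl
Reagents that add atoms: carbon dioxide O=C=O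
Why: Iodine–lithium exchange and carboxylation both proceed with retention at the sp2 carbon, so the carboxyl group ends cis to the methyl group (Z), the less stable geometry that condensation routes do not give.

Step 18
Reactants: 22 8α-hydroxy-15-(tert-butyldiphenylsilyloxy)-5αH-10-epi-eudesma-1,3,11(13)-trien-6α,12-olide; 28 (2Z)-2-[(tert-butyldimethylsilyloxy)methyl]but-2-enoic acid
Product: 29 8β-{(2Z)-2-[(tert-butyldimethylsilyloxy)methyl]but-2-enoyloxy}-15-(tert-butyldiphenylsilyloxy)-5αH-10-epi-eudesma-1,3,11(13)-trien-6α,12-olide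
Conditions: PPh3, DIAD, toluene, 0 → 40 °C
Reagents that add atoms: none
Why: Mitsunobu esterification with SN2 inversion at C8 (8α-OH to 8β-ester); the carboxylate is the nucleophile, so no acyl-transfer catalyst can isomerise the Z-acid.

Step 19
Reactants: 29 8β-{(2Z)-2-[(tert-butyldimethylsilyloxy)methyl]but-2-enoyloxy}-15-(tert-butyldiphenylsilyloxy)-5αH-10-epi-eudesma-1,3,11(13)-trien-6α,12-olide
Product: 31 15-O-tert-butyldiphenylsilyl, side-chain O-tert-butyldimethylsilyl ether of the target (1β,10α-epoxide), via germacratriene 30 (not isolated)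
Conditions: hν (300 nm, Pyrex), Et2O, 2 mM, −40 °C, to partial conversion; lamp off; DMDO (acetone, 1.1 equiv on triene), −40 → −20 °C
Reagents that add atoms: dimethyldioxirane CC1(C)OO1
Why: Excitation of the homoannular diene (the acrylate units do not absorb at 300 nm) triggers the photochemically allowed conrotatory 6π-electrocyclic opening of the C5–C10 σ-bond, the reaction type by which fused cyclohexa-1,3-dienes such as provitamin-D steroids, eudesma-1,3-dienes and cis-bicyclo[4.4.0]deca-2,4-dienes give (cyclo)hexatrienes. No ring is closed by bond formation in this event: the ten-membered ring C1–C10 arises by cleavage of the zero-atom bridge of the decalin, and the oxirane is then closed by concerted oxygen transfer from the dioxirane to C1=C10. The sense of conrotation follows the ground-state helicity of the diene: the trans-lactone holds ring B in one chair, in which the cis fusion makes C5–C6 pseudo-axial and C10–C9 pseudo-equatorial on ring A, and the axial bond turns inward while the equatorial bond turns outward, so C6 ends cis to C3 across C4=C5, C9 ends trans to C2 across C1=C10 and C2=C3 stays Z. This torquoselectivity is what the step needs most, and it is secured by the cis C5/C10 fusion (steps 1 and 6) and the lactone lock (step 12); a trans-fused epimer would give the 4,5-trans triene. Triene 30 can re-close thermally by the disrotatory path and is therefore oxidised cold without isolation. For site selectivity, C1=C10 is the only trialkyl-substituted, strained E-olefin, C4=C5 is deactivated by two allylic C–O bonds, C2=C3 is the least nucleophilic bond of the triene and the acrylates are electron-poor. C1 and C10 are set together by attack on the outer face of the E-olefin once the C1=C10 unit has swung into the usual germacranolide conformation with C14 on the β face, which should give the 1β,10α (1R,10R) epoxide.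

Step 20
Reactants: 31 15-O-tert-butyldiphenylsilyl, side-chain O-tert-butyldimethylsilyl ether of the target
Product: 32 1β,10α-epoxy-15-hydroxy-8β-[(2Z)-2-(hydroxymethyl)but-2-enoyloxy]germacra-2Z,4(ring-cis; 4E by CIP),11(13)-trien-6α,12-olide (CNP0293319.2)
Conditions: TBAF, AcOH (1:1), THF, 0 → 23 °C
Reagents that add atoms: none
Why: Buffered fluoride cleaves both primary allylic silyl ethers; the buffer keeps the medium neutral enough for the α-methylene lactone, the esters and the vinyl epoxide.

## Compound list

1 | 2-(trimethylsilyloxy)buta-1,3-diene | C=CC(=C)O[Si](C)(C)C | starting material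
2 | (2E)-4,4-dimethoxybut-2-enal | COC(OC)/C=C/C=O | starting material
3 | (1R,6R)-6-(dimethoxymethyl)-4-(trimethylsilyloxy)cyclohex-3-ene-1-carbaldehyde | COC(OC)[C@H]1[C@H](C=O)CC=C(O[Si](C)(C)C)C1 | intermediate
4 | (1R,6R)-6-(dimethoxymethyl)-4-oxocyclohex-2-ene-1-carbaldehyde | COC(OC)[C@H]1[C@H](C=O)C=CC(=O)C1 | intermediate
5 | (5R)-4-[(tert-butyldimethylsilyloxy)methylidene]-5-(dimethoxymethyl)cyclohex-2-en-1-one (E/Z mixture) | COC(OC)[C@H]1C(=CO[Si](C)(C)C(C)(C)C)C=CC(=O)C1 | intermediate
6 | (2R)-but-3-ene-1,2-diol | C=C[C@@H](O)CO | starting material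
7 | (2R)-2-hydroxybut-3-en-1-yl trifluoromethanesulfonate | C=C[C@@H](O)COS(=O)(=O)C(F)(F)F | intermediate (not isolated)
8 | (2R)-2-(tert-butyldimethylsilyloxy)but-3-en-1-yl trifluoromethanesulfonate | C=C[C@@H](O[Si](C)(C)C(C)(C)C)COS(=O)(=O)C(F)(F)F | intermediate
9 | lithium cross-conjugated dienolate of 5 | COC(OC)[C@H]1C(=CO[Si](C)(C)C(C)(C)C)C=CC(O[Li])=C1 | intermediate (not isolated)
10 | (5R,6R)-6-[(2S)-2-(tert-butyldimethylsilyloxy)but-3-en-1-yl]-4-[(tert-butyldimethylsilyloxy)methylidene]-5-(dimethoxymethyl)cyclohex-2-en-1-one | COC(OC)[C@H]1C(=CO[Si](C)(C)C(C)(C)C)C=CC(=O)[C@@H]1C[C@H](O[Si](C)(C)C(C)(C)C)C=C | intermediate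
11 | lithium dienolate of 10 | COC(OC)[C@H]1C(=CO[Si](C)(C)C(C)(C)C)C=CC(O[Li])=C1C[C@H](O[Si](C)(C)C(C)(C)C)C=C | intermediate (not isolated)
12 | (5S,6S)-6-[(2S)-2-(tert-butyldimethylsilyloxy)but-3-en-1-yl]-4-[(tert-butyldimethylsilyloxy)methylidene]-5-(dimethoxymethyl)-6-methylcyclohex-2-en-1-one | COC(OC)[C@H]1C(=CO[Si](C)(C)C(C)(C)C)C=CC(=O)[C@@]1(C)C[C@H](O[Si](C)(C)C(C)(C)C)C=C | intermediate
13 | cyclohex-2-en-1-ol from 12 (C1 epimers) | COC(OC)[C@H]1C(=CO[Si](C)(C)C(C)(C)C)C=CC(O)[C@@]1(C)C[C@H](O[Si](C)(C)C(C)(C)C)C=C | intermediate (not isolated)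
14 | (5R,6R)-5-[(2S)-2-(tert-butyldimethylsilyloxy)but-3-en-1-yl]-6-(dimethoxymethyl)-5-methylcyclohexa-1,3-diene-1-carbaldehyde | COC(OC)[C@H]1C(C=O)=CC=C[C@@]1(C)C[C@H](O[Si](C)(C)C(C)(C)C)C=C | intermediate
15 | [(5R,6R)-5-[(2S)-2-(tert-butyldimethylsilyloxy)but-3-en-1-yl]-6-(dimethoxymethyl)-5-methylcyclohexa-1,3-dien-1-yl]methanol | COC(OC)[C@H]1C(CO)=CC=C[C@@]1(C)C[C@H](O[Si](C)(C)C(C)(C)C)C=C | intermediate
16 | tert-butyldiphenylsilyl ether of 15 | COC(OC)[C@H]1C(CO[Si](c2ccccc2)(c2ccccc2)C(C)(C)C)=CC=C[C@@]1(C)C[C@H](O[Si](C)(C)C(C)(C)C)C=C | intermediate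
17 | methyl 2-(bromomethyl)prop-2-enoate | C=C(CBr)C(=O)OC | starting material
18 | methyl (2Z,4S)-2-(bromomethyl)-4-(tert-butyldimethylsilyloxy)-5-[(1R,6R)-5-(tert-butyldiphenylsilyloxymethyl)-6-(dimethoxymethyl)-1-methylcyclohexa-2,4-dien-1-yl]pent-2-enoate | COC(OC)[C@H]1C(CO[Si](c2ccccc2)(c2ccccc2)C(C)(C)C)=CC=C[C@@]1(C)C[C@H](O[Si](C)(C)C(C)(C)C)/C=C(\CBr)C(=O)OC | intermediate
19 | methyl (2Z,4S)-2-(bromomethyl)-4-(tert-butyldimethylsilyloxy)-5-[(1R,6R)-5-(tert-butyldiphenylsilyloxymethyl)-6-formyl-1-methylcyclohexa-2,4-dien-1-yl]pent-2-enoate | O=C[C@H]1C(CO[Si](c2ccccc2)(c2ccccc2)C(C)(C)C)=CC=C[C@@]1(C)C[C@H](O[Si](C)(C)C(C)(C)C)/C=C(\CBr)C(=O)OC | intermediate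
20 | ring-B-closed 6α-hydroxy methyl ester (methyl 2-(decalinyl)acrylate) | COC(=O)C(=C)[C@H]1[C@H](O)[C@H]2C(CO[Si](c3ccccc3)(c3ccccc3)C(C)(C)C)=CC=C[C@@]2(C)C[C@@H]1O[Si](C)(C)C(C)(C)C | intermediate (not isolated)
21 | 8α-(tert-butyldimethylsilyloxy)-15-(tert-butyldiphenylsilyloxy)-5αH-10-epi-eudesma-1,3,11(13)-trien-6α,12-olide | C=C1C(=O)O[C@@H]2[C@H]3C(CO[Si](c4ccccc4)(c4ccccc4)C(C)(C)C)=CC=C[C@@]3(C)C[C@H](O[Si](C)(C)C(C)(C)C)[C@@H]12 | intermediate
22 | 8α-hydroxy-15-(tert-butyldiphenylsilyloxy)-5αH-10-epi-eudesma-1,3,11(13)-trien-6α,12-olide | C=C1C(=O)O[C@@H]2[C@H]3C(CO[Si](c4ccccc4)(c4ccccc4)C(C)(C)C)=CC=C[C@@]3(C)C[C@H](O)[C@@H]12 | intermediate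
23 | (2E)-but-2-enal | C/C=C/C=O | starting material
24 | (2Z)-2-iodobut-2-enal | C/C=C(\I)C=O | intermediate
25 | (2Z)-2-iodobut-2-en-1-ol | C/C=C(\I)CO | intermediate
26 | tert-butyl{[(2Z)-2-iodobut-2-en-1-yl]oxy}dimethylsilane | C/C=C(\I)CO[Si](C)(C)C(C)(C)C | intermediate
27 | (E)-1-[(tert-butyldimethylsilyloxy)methyl]prop-1-enyllithium | C/C=C(\[Li])CO[Si](C)(C)C(C)(C)C | intermediate (not isolated)
28 | (2Z)-2-[(tert-butyldimethylsilyloxy)methyl]but-2-enoic acid | C/C=C(\C(=O)O)CO[Si](C)(C)C(C)(C)C | intermediate
29 | 8β-{(2Z)-2-[(tert-butyldimethylsilyloxy)methyl]but-2-enoyloxy}-15-(tert-butyldiphenylsilyloxy)-5αH-10-epi-eudesma-1,3,11(13)-trien-6α,12-olide | C=C1C(=O)O[C@@H]2[C@H]3C(CO[Si](c4ccccc4)(c4ccccc4)C(C)(C)C)=CC=C[C@@]3(C)C[C@@H](OC(=O)/C(=C\C)CO[Si](C)(C)C(C)(C)C)[C@@H]12 | intermediate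
30 | corresponding germacra-1(10)E,2Z,4(ring-cis),11(13)-tetraen-6α,12-olide | C=C1C(=O)O[C@@H]2/C=C(CO[Si](c3ccccc3)(c3ccccc3)C(C)(C)C)\C=C/C=C(\C)C[C@@H](OC(=O)/C(=C\C)CO[Si](C)(C)C(C)(C)C)[C@@H]12 | intermediate (not isolated)
31 | 1β,10α-epoxide of 30 (bis-silyl ether of the target) | C=C1C(=O)O[C@@H]2/C=C(CO[Si](c3ccccc3)(c3ccccc3)C(C)(C)C)\C=C/[C@H]3O[C@]3(C)C[C@@H](OC(=O)/C(=C\C)CO[Si](C)(C)C(C)(C)C)[C@@H]12 | intermediate
32 | CNP0293319.2 | C=C1C(=O)O[C@@H]2/C=C(CO)\C=C/[C@H]3O[C@]3(C)C[C@@H](OC(=O)/C(=C\C)CO)[C@@H]12 | target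

## Step count and least certain steps

Total step count: 20. Longest linear sequence: 15 steps (steps 1, 2, 3, 5–13, 18, 19, 20). Steps 4 and 14–17 are convergent branches.

**Step 19 (key step).** The most likely failure is poor facial selectivity in the oxygen transfer.
- The triene is born in a folded conformer in which C14 still lies on the α face, inherited from the 10α-methyl group of 29. The desired epoxide requires the C1=C10 unit to rotate through the ring before the oxidant arrives. If the oxidant is faster than this rotation, or if the two conformers are oxidised at similar rates, both epoxide diastereomers form.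
- Secondary risks are photochemical re-closure or E/Z isomerisation of the triene at high conversion, and consumption of unreacted diene by the oxidant.
- Fallback: keep the photochemical opening, but replace substrate control by reagent control. The cold photolysate of 29 is added to a Shi epoxidation mixture (D-fructose-derived ketone, Oxone, buffered MeCN/dimethoxymethane/water, −10 °C). The chiral dioxirane selects the enantioface of the E-trisubstituted olefin that corresponds to the (1R,10R) epoxide, whichever conformer presents it. The fallback sets out from 29 (through 30) and returns at 31. It makes no new compound.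

**Step 1.** The cationic Lewis acid may ionise the dimethyl acetal of 2, with Mukaiyama-type attack of the silyl enol diene, or induce only modest enantioselectivity.
- Fallback: an auxiliary-controlled thermal cycloaddition that needs no Lewis acid.
- trans-2,5-Diphenylpyrrolidine (enantiomer chosen for the configuration of 4) is condensed with (3E)-4-methoxybut-3-en-2-one to give (3E)-4-(trans-2,5-diphenylpyrrolidin-1-yl)but-3-en-2-one F1.
- KHMDS and TBSCl convert it into trans-1-[(1E)-3-(tert-butyldimethylsilyloxy)buta-1,3-dien-1-yl]-2,5-diphenylpyrrolidine F2.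
- Cycloaddition with 2 in toluene at 0–23 °C should give (1S,6R)-4-(tert-butyldimethylsilyloxy)-6-(dimethoxymethyl)-2-(trans-2,5-diphenylpyrrolidin-1-yl)cyclohex-3-ene-1-carbaldehyde F3.
- Dilute HF in MeCN at 0 °C hydrolyses the enol ether and eliminates the amine. The fallback sets out from 2 and returns at 4; step 2 is skipped.

**Step 12.** Two processes threaten the ring closure: 1,4-elimination of the C8 silyloxy group from the γ-oxygenated allylchromium species, and closure through the alternative chair, which would give the C6/C7 epimers.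
- Fallback: an intramolecular Hosomi–Sakurai reaction, in which the nucleophile is inert until the aldehyde is activated and the transition state is open.
- Cross-metathesis of 16 with methyl 2-[(trimethylsilyl)methyl]prop-2-enoate gives methyl (2Z,4S)-4-(tert-butyldimethylsilyloxy)-5-[(1R,6R)-5-(tert-butyldiphenylsilyloxymethyl)-6-(dimethoxymethyl)-1-methylcyclohexa-2,4-dien-1-yl]-2-[(trimethylsilyl)methyl]pent-2-enoate F4.
- Acetal cleavage as in step 11 gives the corresponding 6-formyl compound F5.
- BF3·OEt2 in CH2Cl2 at −78 °C closes ring B to 20, which lactonises to 21. The fallback sets out from 16 and returns at 21.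

**Step 18.** The carboxylate has to enter the axial position at C8, syn to the axial C1 of ring A. The displacement may be slow, and the activated alcohol may instead eliminate or return unchanged.
- Fallback: invert C8 before ring B exists.
- HF·pyridine converts 18 into methyl (2Z,4S)-2-(bromomethyl)-5-[(1R,6R)-5-(tert-butyldiphenylsilyloxymethyl)-6-(dimethoxymethyl)-1-methylcyclohexa-2,4-dien-1-yl]-4-hydroxypent-2-enoate F6.
- Mitsunobu esterification with 28 on this unhindered allylic alcohol (SN2′ is blocked by the fully substituted C11) gives the (4R)-ester, methyl (2Z,4R)-2-(bromomethyl)-4-{(2Z)-2-[(tert-butyldimethylsilyloxy)methyl]but-2-enoyloxy}-5-[(1R,6R)-5-(tert-butyldiphenylsilyloxymethyl)-6-(dimethoxymethyl)-1-methylcyclohexa-2,4-dien-1-yl]pent-2-enoate F7.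
- Acetal cleavage as in step 11 gives the 6-formyl compound F8, and CrCl2 closes ring B and the lactone.
- The price is that the C8 ester is then axial in the ring closure, so lower diastereoselectivity has to be accepted. The fallback sets out from 18 and returns at 29.

## Further compounds

F0 | step 19 | none | none
F1 | step 1 | (3E)-4-(trans-2,5-diphenylpyrrolidin-1-yl)but-3-en-2-one (one enantiomer; the SMILES of F1–F3 omit the configuration of the auxiliary) | CC(=O)/C=C/N1C(c2ccccc2)CCC1c1ccccc1
F2 | step 1 | trans-1-[(1E)-3-(tert-butyldimethylsilyloxy)buta-1,3-dien-1-yl]-2,5-diphenylpyrrolidine | C=C(O[Si](C)(C)C(C)(C)C)/C=C/N1C(c2ccccc2)CCC1c1ccccc1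
F3 | step 1 | (1S,6R)-4-(tert-butyldimethylsilyloxy)-6-(dimethoxymethyl)-2-(trans-2,5-diphenylpyrrolidin-1-yl)cyclohex-3-ene-1-carbaldehyde | COC(OC)[C@H]1[C@H](C=O)[C@H](N2C(c3ccccc3)CCC2c2ccccc2)C=C(O[Si](C)(C)C(C)(C)C)C1
F4 | step 12 | methyl (2Z,4S)-4-(tert-butyldimethylsilyloxy)-5-[(1R,6R)-5-(tert-butyldiphenylsilyloxymethyl)-6-(dimethoxymethyl)-1-methylcyclohexa-2,4-dien-1-yl]-2-[(trimethylsilyl)methyl]pent-2-enoate | COC(OC)[C@H]1C(CO[Si](c2ccccc2)(c2ccccc2)C(C)(C)C)=CC=C[C@@]1(C)C[C@H](O[Si](C)(C)C(C)(C)C)/C=C(\C[Si](C)(C)C)C(=O)OC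
F5 | step 12 | methyl (2Z,4S)-4-(tert-butyldimethylsilyloxy)-5-[(1R,6R)-5-(tert-butyldiphenylsilyloxymethyl)-6-formyl-1-methylcyclohexa-2,4-dien-1-yl]-2-[(trimethylsilyl)methyl]pent-2-enoate | O=C[C@H]1C(CO[Si](c2ccccc2)(c2ccccc2)C(C)(C)C)=CC=C[C@@]1(C)C[C@H](O[Si](C)(C)C(C)(C)C)/C=C(\C[Si](C)(C)C)C(=O)OC
F6 | step 18 | methyl (2Z,4S)-2-(bromomethyl)-5-[(1R,6R)-5-(tert-butyldiphenylsilyloxymethyl)-6-(dimethoxymethyl)-1-methylcyclohexa-2,4-dien-1-yl]-4-hydroxypent-2-enoate | COC(OC)[C@H]1C(CO[Si](c2ccccc2)(c2ccccc2)C(C)(C)C)=CC=C[C@@]1(C)C[C@H](O)/C=C(\CBr)C(=O)OC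
F7 | step 18 | methyl (2Z,4R)-2-(bromomethyl)-4-{(2Z)-2-[(tert-butyldimethylsilyloxy)methyl]but-2-enoyloxy}-5-[(1R,6R)-5-(tert-butyldiphenylsilyloxymethyl)-6-(dimethoxymethyl)-1-methylcyclohexa-2,4-dien-1-yl]pent-2-enoate | COC(OC)[C@H]1C(CO[Si](c2ccccc2)(c2ccccc2)C(C)(C)C)=CC=C[C@@]1(C)C[C@@H](OC(=O)/C(=C\C)CO[Si](C)(C)C(C)(C)C)/C=C(\CBr)C(=O)OC
F8 | step 18 | methyl (2Z,4R)-2-(bromomethyl)-4-{(2Z)-2-[(tert-butyldimethylsilyloxy)methyl]but-2-enoyloxy}-5-[(1R,6R)-5-(tert-butyldiphenylsilyloxymethyl)-6-formyl-1-methylcyclohexa-2,4-dien-1-yl]pent-2-enoate | O=C[C@H]1C(CO[Si](c2ccccc2)(c2ccccc2)C(C)(C)C)=CC=C[C@@]1(C)C[C@@H](OC(=O)/C(=C\C)CO[Si](C)(C)C(C)(C)C)/C=C(\CBr)C(=O)OC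
A1 | alternative 1 | seco-aldehyde: (2E,4Z)-dienal with 1,10-epoxide, C8 ester and 2-(bromomethyl)enoate terminus | O=C/C=C(CO[Si](c1ccccc1)(c1ccccc1)C(C)(C)C)\C=C/[C@H]1O[C@]1(C)C[C@@H](OC(=O)/C(=C\C)CO[Si](C)(C)C(C)(C)C)/C=C(\CBr)C(=O)OC
A2 | alternative 2 | metathesis tetraene: α-methylene lactone with C6 dienyl and C7 side chain ending in a vinyl epoxide | C=C1C(=O)O[C@H](/C=C(CO[Si](c2ccccc2)(c2ccccc2)C(C)(C)C)\C=C)[C@H]1[C@H](OC(=O)/C(=C\C)CO[Si](C)(C)C(C)(C)C)C[C@@]2(C)O[C@@H]2C=C
A3 | alternative 3 | cis-1-[1-(tert-butyldimethylsilyloxy)-3-methylbuta-1,3-dien-2-yl]-6-isopropenyl-4-(tert-butyldimethylsilyloxymethyl)cyclohexa-2,4-dien-1-ol | CC(=C)[C@@H]1C=CC(CO[Si](C)(C)C(C)(C)C)=C[C@]1(O)C(=CO[Si](C)(C)C(C)(C)C)C(C)=C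
A4 | alternative 3 | 6-isopropenyl-4-(tert-butyldimethylsilyloxymethyl)cyclohexa-2,4-dien-1-one | CC(=C)[C@@H]1C=CC(CO[Si](C)(C)C(C)(C)C)=CC1=O
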